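Atom numbers C1–C20 refer to the target: lactone carbonyl C1, enol carbon C3, ring carbinol C5, chain carbinols C7, C9 and C11, nonyl tail C12–C20. Compound numbers 1–23 are those of the steps and of the compound list.

## Analysis of the target

Compound 23 is the enol form of a 3-oxo-δ-lactone (a 4-hydroxy-5,6-dihydro-2H-pyran-2-one) that carries a 2,4,6-trihydroxypentadecyl chain on its ring carbinol. It is a linear C20 chain with oxygen on every odd carbon from C1 to C11 and four stereocentres: 5R, 7R, 9S and 11S. In the zigzag projection C5/C7 are syn, C7/C9 are anti and C9/C11 are syn, so no single repeated 1,3-diol protocol gives all three relationships. The sensitive part is the β-keto lactone. The vinylogous acid is easily ring-opened, the C5 oxygen sits β to the C3 carbonyl (elimination, retro-aldol across C4–C5), and the free C7 hydroxyl is 1,5 to that carbonyl, so the heterocycle has to be closed last. The difficulty is stereocontrol on a flexible, unbranched chain with no ring or branch to relay information, together with protecting groups that must come off without harming the enol lactone. The plan rests on C11: it is syn-1,3 to C9 and is followed only by the saturated tail C12–C20. Its oxygen can therefore be brought in from C13 by an allylic 1,3-shift, and the alkene that the shift leaves at C12=C13 needs only saturation.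

## Retrosynthetic reasoning

**Lactone C1–O bond and the two acetals (23 ⇒ 22 ⇒ 21).** The ring is opened first, at the ester bond between C1 and the C5 oxygen, because the enol lactone tolerates the least handling. This gives the open-chain keto ester 22, in which only the six-membered lactone can form (closure through the C7 oxygen would be eight-membered). 22 is drawn from 21, where the C5/C7 and C9/C11 diols are masked as two six-membered acetals. Forward, the four hydroxyls are unmasked under aqueous acid and the ring is closed under mild base, where the stabilised enolate of 23 is the thermodynamic sink.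

**C2–C3 bond (21 ⇒ 19 + 20).** Cutting between C2 and C3 removes the two-carbon acetate unit 20 and leaves the methyl ester 19. The β-dicarbonyl, the most reactive array in the molecule, is thus made in the last C–C bond-forming step. Forward, a crossed Claisen condensation must acylate the enolate of 20 with 19 faster than 19 is enolised.

**C5 carbinol and the acetonide (19 ⇒ 18 ⇒ 17).** C5 is traced to a ketone. A hydroxyl-directed reduction of the β-hydroxy ketone 17 sets C5 syn to C7 from the existing C7 centre, so no new chiral reagent is needed. The acetonide of 19 only protects the 1,3-diol of 18 through the enolate chemistry.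

**C6–C7 bond (17 ⇒ 12 + 15).** 17 is the aldol adduct of the aldehyde 12 and the four-carbon dienolate 15, which brings in C3–C6 in one piece and is made in two steps from 13 via 14. The cut is at C6–C7 and not at C4–C5 because the C9 acetal oxygen of 12 sits β to the aldehyde and can direct the nucleophile to the anti face, which is the C7/C9 relationship of the target. Forward, the aldol must run under a non-chelating Lewis acid so that this 1,3-induction operates.

**Functional-group adjustments (12 ⇒ 11 ⇒ 10 ⇒ 9).** The aldehyde 12 comes from the primary alcohol 11, and 11 from the silyl ether 10. 10 is the saturated form of the alkenyl acetal 9. The C12=C13 double bond has no function in the target and is removed by a metal-free hydrogen transfer that spares the benzylic acetal.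

**C11–O bond and the acetal ring (9 ⇒ 8 ⇒ 6 + 7).** This is the strategic disconnection. The syn acetal 9 is the trapped form of the allylic 1,3-diol 8, and 8 is the 1,3-transposition isomer of the allylic alcohol 6, which has its hydroxyl on C13 and its alkene at C11=C12. C11 then need not be made by an asymmetric reaction at all: its configuration is dictated by C9 through the chair of the acetal formed with 7. Both C13 epimers and both alkene geometries of 6 converge, so 6 may be racemic at C13 and of any geometry. Forward, the transposition must be reversible and faster than ionisation, and the acetal exchange must withdraw only the C11 isomer.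

**C11=C12 bond (6 ⇒ 4 + 5).** The disubstituted alkene of 6 is the natural cross-metathesis seam between the homoallylic alcohol 4 and the racemic allylic alcohol 5, both terminal alkenes. Neither hydroxyl needs protection.

**C9–C10 bond (4 ⇒ 2 + 3; 2 ⇐ 1).** C9 is the only stereocentre set by an asymmetric reagent, through enantioselective allylation. Starting from the alcohol 2 and the allyl donor 3 at the alcohol oxidation level saves an oxidation step. 2 is the monosilyl ether of the symmetric diol 1.

## Alternatives that were turned down

**Alternative 1: anion relay at C9.**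
- Disconnection: C8–C9 and C9–C10 are both cut, and C9 becomes a carbonyl dianion equivalent.
- Forward key step: the lithiated silyl dithiane A2 opens the nonyl epoxide A3 at C10. A strongly Lewis-basic cosolvent then triggers 1,4-migration of silicon from C9 to the C11 oxygen (Brook rearrangement). The regenerated C9 anion opens the allyl epoxide A4 at C8 and gives the relay product A1 in one flask.
- For: two skeletal bonds in one operation and full convergence. C7 and C11 enter as independent, enantiopure epoxides, so neither depends on 1,3-induction. The two oxygens leave the step already differentiated (silyl ether at C11, free hydroxyl at C7).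
- Against, for this target: C9 is left as a masked ketone, so the step creates no stereocentre at the position that must relate to both neighbours. The dithiane must be removed next to a terminal alkene, and the carbonyl then reduced anti to C7 under hydroxyl direction. Two enantiopure epoxides are needed, each from its own kinetic resolution. The allyl terminus still has to be turned into C1–C5 with a new centre at C5.
- Comparison: on convergence and on absolute control at C7 this alternative is stronger. The chosen route offers instead a single chiral input (one catalytic allylation giving 4), a racemic partner 5, no thioacetal chemistry, and a key step that sets C11 and protects the C9/C11 diol in the same operation. The step count to a C7–C20 fragment is similar, but the alternative still owes its C9 reduction at that point.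

**Alternative 2: carbonylative ring expansion at the ring end.**
- Disconnection: C3–C4 and C3–O. The ring end is traced to the four-membered lactone A6, and that to the terminal epoxide A5 and carbon monoxide A7.
- Forward key step: the ion pair [(salph)Al(THF)2][Co(CO)4] activates the epoxide, the Co(CO)4 anion opens it at C4, A7 inserts, and the C5 alkoxide closes onto the acyl group. The β-lactone A6 is later enlarged by acylating an acetate enolate and relactonising.
- For: C3 arrives as an activated acyl group with the C5 oxygen already in place and its configuration retained, because attack is at the CH2 terminus. A ketone reduction, a diol protection and a separate ester are saved, and the atom economy is ideal.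
- Against, for this target: the step needs the complete C4–C20 chain A5 with all four stereocentres already assembled, so it does nothing for the stereochemical problem. It needs pressurised A7 and an air-sensitive catalyst. Enolates can attack a β-lactone at the acyl carbon or at C5 (alkyl–oxygen cleavage), and only the first leads on. Three silyl ethers must finally be removed from the enol lactone.
- Comparison: at the ring end this alternative is probably two steps shorter than the chosen end-game, and that point is conceded. The chosen strategy offers in its place a demanding step that does stereochemical work early (9 from 6) and ordinary equipment throughout.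

**Alternative 3: enzymatic assembly of C3–C8.**
- Disconnection: the C3–C8 segment is cut at C4–C5 and C6–C7 into three two-carbon aldehydes.
- Forward key step: 2-deoxyribose-5-phosphate aldolase adds acetaldehyde A9 twice to chloroacetaldehyde A8. The 3,5-dihydroxy aldehyde closes through the C7 oxygen onto C3 and gives the lactol A10.
- For: C5 and C7 are both set by the enzyme in water, syn and with essentially complete enantiocontrol, without protecting groups and from bulk aldehydes.
- Against, for this target: C8 emerges as a chloromethyl group next to an oxygenated carbon, which is a sluggish electrophile. Joining it to a C9–C20 partner with C9 anti to C7 and syn to C11 is the real problem of the target, and the enzymatic step leaves it untouched. In A10 the ring runs through the C7 oxygen and C3 is at the aldehyde level, whereas the target needs the ring through the C5 oxygen and C3 as the enol carbon. A10 would have to be oxidised, opened, protected and extended by C1–C2 anyway. Both aldehydes inhibit the enzyme, which forces dilute fed-batch operation.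
- Comparison: on enantiopurity and atom economy at C5/C7 this alternative is better than the substrate-controlled aldol and reduction that make 17 and 18. The chosen route offers in its place a solution for C9/C11, the part with no enzymatic shortcut, and then adds C3–C6 in one aldol (12 + 15).

Key step: step 4

Assumption: 23 is handled as the enol tautomer drawn; the keto and enol forms of the 3-oxo-δ-lactone interconvert and are not treated separately.

## Route

Step 1
Reactants: 1 propane-1,3-diol
Product: 2 3-(tert-butyldiphenylsilyloxy)propan-1-ol
Conditions: NaH (1.0 equiv), THF, 0 °C to rt; then tBuPh2SiCl (1.0 equiv), rt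
Reagents that add atoms: tert-butyl(chloro)diphenylsilane, CC(C)(C)[Si](Cl)(c1ccccc1)c1ccccc1
Why: O-Silylation of the monosodium alkoxide; one equivalent of NaH on the symmetric diol gives a poorly soluble mono-alkoxide that is silylated faster than the product is deprotonated, so the monoether should predominate. The bulky diphenylsilyl ether is chosen because it has to survive Cs2CO3 at 100 °C, the metathesis and the Lewis-acidic Re2O7 step.

Step 2
Reactants: 2 3-(tert-butyldiphenylsilyloxy)propan-1-ol; 3 allyl acetate
Product: 4 (S)-1-(tert-butyldiphenylsilyloxy)hex-5-en-3-ol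
Conditions: [Ir(cod)Cl]2 (2.5 mol %), (S)-Cl,MeO-BIPHEP (5 mol %), 4-chloro-3-nitrobenzoic acid (10 mol %), Cs2CO3 (20 mol %), 3 (excess), THF, 100 °C, sealed tube
Reagents that add atoms: none
Why: Transfer-hydrogenative carbonyl allylation: the catalyst formed in situ from [Ir(cod)Cl]2, the bisphosphine and the nitrobenzoic acid dehydrogenates 2 to the aldehyde, uses the hydrogen to turn 3 into an iridium-bound allyl nucleophile, and adds it through a closed chair transition state in the chiral pocket, forming C9–C10 and setting C9. The bisphosphine antipode is the one that delivers the 3S alcohol, expected to be the (S)-ligand by analogy with other β-oxygenated primary alcohols. Sense and enantiomeric purity are to be confirmed on 4, because every later centre is relayed from C9.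

Step 3
Reactants: 4 (S)-1-(tert-butyldiphenylsilyloxy)hex-5-en-3-ol; 5 dec-1-en-3-ol (racemic)
Product: 6 (3S)-1-(tert-butyldiphenylsilyloxy)tetradec-5-ene-3,7-diol (both C7 epimers, mainly 5E)
Conditions: second-generation Grubbs catalyst (5 mol %), 5 (3 equiv), CH2Cl2, 40 °C
Reagents that add atoms: none
Why: Olefin cross-metathesis between a rapidly homodimerising homoallylic alkene and a slower, more hindered allylic alcohol used in excess; loss of ethylene drives it and forms the C11=C12 bond. The epimer mixture at the allylic carbinol (C13 of the target) and any Z isomer are of no consequence, because both elements are erased in step 4.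

Step 4
Reactants: 6 (3S)-1-(tert-butyldiphenylsilyloxy)tetradec-5-ene-3,7-diol; 7 benzaldehyde dimethyl acetal
Product: 9 tert-butyl{2-[(2R,4R,6R)-6-[(E)-non-1-enyl]-2-phenyl-1,3-dioxan-4-yl]ethoxy}diphenylsilane, via transposed syn-1,3-diol 8 (not isolated)
Conditions: Re2O7 (3 mol %), 7 (3 equiv), CH2Cl2, 0 °C to rt
Reagents that add atoms: none
Why: Re2O7 condenses with the C13 hydroxyl of 6 to an allylic perrhenate ester, which rearranges through a chair-like [3,3]-sigmatropic transition state so that the C–O bond moves from C13 to C11 and the alkene from C11=C12 to C12=C13; the shift is reversible and has some ion-pair character, so the C13 configuration and the alkene geometry of 6 are lost and do not matter. Among the equilibrating isomers only 8 has a hydroxyl 1,3 to the C9 hydroxyl, and acetal exchange with 7, catalysed by the same Lewis-acidic rhenium species, withdraws it as the 1,3-dioxane 9. The ring closes when the second hydroxyl adds to the oxocarbenium ion of the mixed methyl acetal, a 6-endo-trig closure counted at the C=O+ bond. The closest known reaction type is the Re2O7-catalysed 1,3-transposition of allylic alcohols that carry a neighbouring hydroxyl, with capture of the syn-1,3-diol as its benzylidene acetal. C11 is set under thermodynamic control by the fixed C9 centre: transposition, its reverse and acetal exchange all stay reversible, and the mixture should settle in the chair with the C8 chain, the alkenyl group and phenyl all equatorial, which is the C9/C11 syn (cis-4,6) isomer; the acetal carbon is fixed by the same equatorial preference of phenyl. The E geometry follows from the equatorial position of the heptyl-bearing carbon in the rearrangement chair and from equilibration. The step needs the oxygen at C11 and not at C13, which the ring size secures because an acetal across the C9 and C13 oxygens would be eight-membered, and it needs equilibration to outpace ionisation to dienes or to a cyclic ether through the C9 hydroxyl, which the unactivated secondary allylic system, the low temperature and the low catalyst loading favour. The silyl ether and the C9 centre, which is never allylic, should not be affected.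

Step 5
Reactants: 9 tert-butyl{2-[(2R,4R,6R)-6-[(E)-non-1-enyl]-2-phenyl-1,3-dioxan-4-yl]ethoxy}diphenylsilane
Product: 10 tert-butyl{2-[(2S,4R,6S)-6-nonyl-2-phenyl-1,3-dioxan-4-yl]ethoxy}diphenylsilane
Conditions: 2-nitrobenzenesulfonyl hydrazide (excess, in portions), Et3N, CH2Cl2, rt
Reagents that add atoms: none
Why: Diimide reduction: the hydrazide fragments to diimide, which delivers two hydrogens suprafacially to the unpolarised C12=C13 bond. Unlike hydrogenation over Pd/C it cannot hydrogenolyse the benzylic (and, at C11, allylic) acetal C–O bonds; no stereocentre is involved, and the descriptors change only because the CIP priorities change.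

Step 6
Reactants: 10 tert-butyl{2-[(2S,4R,6S)-6-nonyl-2-phenyl-1,3-dioxan-4-yl]ethoxy}diphenylsilane
Product: 11 2-[(2S,4R,6S)-6-nonyl-2-phenyl-1,3-dioxan-4-yl]ethanol
Conditions: Bu4NF, THF, 0 °C to rt
Reagents that add atoms: none
Why: Fluoride-induced Si–O cleavage driven by the strength of the Si–F bond; the benzylidene acetal is inert to these basic conditions.

Step 7
Reactants: 11 2-[(2S,4R,6S)-6-nonyl-2-phenyl-1,3-dioxan-4-yl]ethanol
Product: 12 2-[(2S,4S,6S)-6-nonyl-2-phenyl-1,3-dioxan-4-yl]acetaldehyde
Conditions: TEMPO (10 mol %), PhI(OAc)2 (1.2 equiv), CH2Cl2, rt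
Reagents that add atoms: none
Why: Oxoammonium-catalysed oxidation of a primary alcohol that stops at the aldehyde and needs no amine base, which limits β-elimination of the C9 acetal oxygen. 12 is to be used without chromatography.

Step 8
Reactants: 13 methyl acetoacetate
Product: 14 methyl 3-(trimethylsilyloxy)but-2-enoate
Conditions: Me3SiCl, Et3N, hexane, rt
Reagents that add atoms: chlorotrimethylsilane, C[Si](C)(C)Cl
Why: O-Silylation of the β-keto ester under soft enolisation; the conjugated enol ether is the stable product and can be distilled.

Step 9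
Reactants: 14 methyl 3-(trimethylsilyloxy)but-2-enoate
Product: 15 1-methoxy-1,3-bis(trimethylsilyloxy)buta-1,3-diene
Conditions: LiN(iPr)2, THF, −78 °C; then Me3SiCl, −78 °C to rt
Reagents that add atoms: chlorotrimethylsilane, C[Si](C)(C)Cl
Why: γ-Deprotonation of the enoate gives the extended ester dienolate, which is trapped on oxygen as the silyl ketene acetal. The diene is moisture-sensitive and is to be used freshly distilled.

Step 10
Reactants: 12 2-[(2S,4S,6S)-6-nonyl-2-phenyl-1,3-dioxan-4-yl]acetaldehyde; 15 1-methoxy-1,3-bis(trimethylsilyloxy)buta-1,3-diene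
Product: 17 methyl (5R)-5-hydroxy-6-[(2S,4R,6S)-6-nonyl-2-phenyl-1,3-dioxan-4-yl]-3-oxohexanoate, via 3-silyloxy enoate adduct 16 (not isolated)
Conditions: BF3·OEt2 (1.1 equiv), CH2Cl2, −78 °C; aq. NaHCO3; then 1 M HCl, THF, 0 °C
Reagents that add atoms: none
Why: Vinylogous Mukaiyama aldol through an open transition state: BF3 activates the aldehyde as a monodentate Lewis acid and the terminal carbon of 15 adds to form C6–C7. With chelation excluded, the C9–O dipole opposes the carbonyl and the nucleophile approaches anti to the C10 ring residue (1,3-anti induction of β-alkoxy aldehydes), which should place the C7 hydroxyl anti to the C9 oxygen (R). The primary adduct 16 keeps the C3 silyl enol ether, which brief dilute acid hydrolyses to the keto ester while the benzylidene acetal stays on.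

Step 11
Reactants: 17 methyl (5R)-5-hydroxy-6-[(2S,4R,6S)-6-nonyl-2-phenyl-1,3-dioxan-4-yl]-3-oxohexanoate
Product: 18 methyl (3R,5S)-3,5-dihydroxy-6-[(2S,4R,6S)-6-nonyl-2-phenyl-1,3-dioxan-4-yl]hexanoate
Conditions: Et2BOMe (1.1 equiv), THF/MeOH (4:1), −78 °C; NaBH4; then AcOH, MeOH azeotrope
Reagents that add atoms: none
Why: Narasaka–Prasad reduction: Et2BOMe ties the C7 hydroxyl and the C5 ketone into a six-membered boron chelate, and NaBH4 attacks its half-chair axially from the face opposite the pseudo-equatorial C8 substituent, which should give the C5/C7 syn diol (C5 R in target numbering). At −78 °C only the ketone of the β-keto ester is reduced.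

Step 12
Reactants: 18 methyl (3R,5S)-3,5-dihydroxy-6-[(2S,4R,6S)-6-nonyl-2-phenyl-1,3-dioxan-4-yl]hexanoate
Product: 19 methyl 2-[(4R,6R)-2,2-dimethyl-6-{[(2S,4S,6S)-6-nonyl-2-phenyl-1,3-dioxan-4-yl]methyl}-1,3-dioxan-4-yl]acetate
Conditions: Me2C(OMe)2, pyridinium p-toluenesulfonate (cat.), CH2Cl2, rt
Reagents that add atoms: 2,2-dimethoxypropane, COC(C)(C)OC
Why: Acid-catalysed transketalisation; the syn-1,3-diol closes to the chair dioxane with both ring substituents equatorial, which masks both hydroxyls for the enolate chemistry of step 13. The weak pyridinium acid should not open the benzylidene acetal, and any exchange there would be harmless because both acetals are removed together in step 14.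

Step 13
Reactants: 19 methyl 2-[(4R,6R)-2,2-dimethyl-6-{[(2S,4S,6S)-6-nonyl-2-phenyl-1,3-dioxan-4-yl]methyl}-1,3-dioxan-4-yl]acetate; 20 methyl acetate
Product: 21 methyl 4-[(4R,6R)-2,2-dimethyl-6-{[(2S,4S,6S)-6-nonyl-2-phenyl-1,3-dioxan-4-yl]methyl}-1,3-dioxan-4-yl]-3-oxobutanoate
Conditions: 20 (4 equiv), LiN(iPr)2 (4 equiv), THF, −78 °C; then 19, −78 to −40 °C; AcOH
Reagents that add atoms: none
Why: Crossed Claisen condensation: the lithium enolate of 20 adds to the methyl ester of 19, methoxide leaves, and the β-keto ester formed is deprotonated at once, which makes the condensation irreversible and forms C2–C3. An excess of enolate at low temperature is used so that addition outruns proton transfer from C4 of 19, which would open the acetonide by β-elimination.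

Step 14
Reactants: 21 methyl 4-[(4R,6R)-2,2-dimethyl-6-{[(2S,4S,6S)-6-nonyl-2-phenyl-1,3-dioxan-4-yl]methyl}-1,3-dioxan-4-yl]-3-oxobutanoate
Product: 23 (6R)-4-hydroxy-6-[(2R,4S,6S)-2,4,6-trihydroxypentadecyl]-5,6-dihydro-2H-pyran-2-one, via tetraol methyl ketoester 22 (not isolated)
Conditions: 1 M aq. HCl, THF, rt; concentrate; K2CO3, MeOH, 0 °C to rt; then 1 M HCl to pH 3
Reagents that add atoms: none
Why: Aqueous acid hydrolyses the acetonide and the benzylidene acetal to 22 without cleaving the methyl ester, and water keeps any C7-to-C3 hemiketal from dehydrating. K2CO3 then lets the C5 oxygen attack C1 in a 6-exo-trig transesterification, and the lactone is held as its stabilised enolate, the thermodynamic sink, which also shields the β-hydroxy ketone from retro-aldol cleavage; acidification should release 23. Closure through the C7 or C9 oxygen would give eight- or ten-membered rings and should not compete, and no stereocentre is touched.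

## Compound list

1 | propane-1,3-diol | OCCCO | starting material
2 | 3-(tert-butyldiphenylsilyloxy)propan-1-ol | OCCCO[Si](C(C)(C)C)(c1ccccc1)c1ccccc1 | intermediate
3 | allyl acetate | C=CCOC(C)=O | starting material
4 | (S)-1-(tert-butyldiphenylsilyloxy)hex-5-en-3-ol | C=CC[C@H](O)CCO[Si](C(C)(C)C)(c1ccccc1)c1ccccc1 | intermediate
5 | dec-1-en-3-ol (racemic) | C=CC(O)CCCCCCC | starting material
6 | (3S)-1-(tert-butyldiphenylsilyloxy)tetradec-5-ene-3,7-diol (both C7 epimers, mainly 5E) | CCCCCCCC(O)/C=C/C[C@H](O)CCO[Si](C(C)(C)C)(c1ccccc1)c1ccccc1 | intermediate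
7 | benzaldehyde dimethyl acetal | COC(OC)c1ccccc1 | starting material
8 | (3R,5R,6E)-1-(tert-butyldiphenylsilyloxy)tetradec-6-ene-3,5-diol (formed in the flask) | CCCCCCC/C=C/[C@H](O)C[C@H](O)CCO[Si](C(C)(C)C)(c1ccccc1)c1ccccc1 | intermediate
9 | tert-butyl{2-[(2R,4R,6R)-6-[(E)-non-1-enyl]-2-phenyl-1,3-dioxan-4-yl]ethoxy}diphenylsilane (all-cis dioxane across the C9 and C11 oxygens) | CCCCCCC/C=C/[C@H]1C[C@@H](CCO[Si](C(C)(C)C)(c2ccccc2)c2ccccc2)O[C@@H](c2ccccc2)O1 | intermediate
10 | tert-butyl{2-[(2S,4R,6S)-6-nonyl-2-phenyl-1,3-dioxan-4-yl]ethoxy}diphenylsilane | CCCCCCCCC[C@H]1C[C@@H](CCO[Si](C(C)(C)C)(c2ccccc2)c2ccccc2)O[C@@H](c2ccccc2)O1 | intermediate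
11 | 2-[(2S,4R,6S)-6-nonyl-2-phenyl-1,3-dioxan-4-yl]ethanol | CCCCCCCCC[C@H]1C[C@@H](CCO)O[C@@H](c2ccccc2)O1 | intermediate
12 | 2-[(2S,4S,6S)-6-nonyl-2-phenyl-1,3-dioxan-4-yl]acetaldehyde | CCCCCCCCC[C@H]1C[C@@H](CC=O)O[C@@H](c2ccccc2)O1 | intermediate
13 | methyl acetoacetate | CC(=O)CC(=O)OC | starting material
14 | methyl 3-(trimethylsilyloxy)but-2-enoate | CC(O[Si](C)(C)C)=CC(=O)OC | intermediate
15 | 1-methoxy-1,3-bis(trimethylsilyloxy)buta-1,3-diene | C=C(O[Si](C)(C)C)C=C(OC)O[Si](C)(C)C | intermediate
16 | methyl (5R)-5-hydroxy-6-[(2S,4R,6S)-6-nonyl-2-phenyl-1,3-dioxan-4-yl]-3-(trimethylsilyloxy)hex-2-enoate (formed in the flask; shown with the C7 oxygen as free hydroxyl) | CCCCCCCCC[C@H]1C[C@@H](C[C@@H](O)CC(O[Si](C)(C)C)=CC(=O)OC)O[C@@H](c2ccccc2)O1 | intermediate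
17 | methyl (5R)-5-hydroxy-6-[(2S,4R,6S)-6-nonyl-2-phenyl-1,3-dioxan-4-yl]-3-oxohexanoate | CCCCCCCCC[C@H]1C[C@@H](C[C@@H](O)CC(=O)CC(=O)OC)O[C@@H](c2ccccc2)O1 | intermediate
18 | methyl (3R,5S)-3,5-dihydroxy-6-[(2S,4R,6S)-6-nonyl-2-phenyl-1,3-dioxan-4-yl]hexanoate | CCCCCCCCC[C@H]1C[C@@H](C[C@@H](O)C[C@@H](O)CC(=O)OC)O[C@@H](c2ccccc2)O1 | intermediate
19 | methyl 2-[(4R,6R)-2,2-dimethyl-6-{[(2S,4S,6S)-6-nonyl-2-phenyl-1,3-dioxan-4-yl]methyl}-1,3-dioxan-4-yl]acetate | CCCCCCCCC[C@H]1C[C@@H](C[C@@H]2C[C@H](CC(=O)OC)OC(C)(C)O2)O[C@@H](c3ccccc3)O1 | intermediate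
20 | methyl acetate | COC(C)=O | starting material
21 | methyl 4-[(4R,6R)-2,2-dimethyl-6-{[(2S,4S,6S)-6-nonyl-2-phenyl-1,3-dioxan-4-yl]methyl}-1,3-dioxan-4-yl]-3-oxobutanoate | CCCCCCCCC[C@H]1C[C@@H](C[C@@H]2C[C@H](CC(=O)CC(=O)OC)OC(C)(C)O2)O[C@@H](c3ccccc3)O1 | intermediate
22 | methyl (5R,7R,9S,11S)-5,7,9,11-tetrahydroxy-3-oxoicosanoate (formed in the flask) | CCCCCCCCC[C@H](O)C[C@H](O)C[C@@H](O)C[C@@H](O)CC(=O)CC(=O)OC | intermediate
23 | (6R)-4-hydroxy-6-[(2R,4S,6S)-2,4,6-trihydroxypentadecyl]-5,6-dihydro-2H-pyran-2-one | CCCCCCCCC[C@H](O)C[C@H](O)C[C@@H](O)C[C@@H]1CC(O)=CC(=O)O1 | target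

## Step count and least certain steps

Total step count: 14 (steps 8 and 9 prepare the dienolate 15 on a side branch).
Longest linear sequence: 12 steps (steps 1–7 and 10–14, from 1 to 23).

**Step 4 (key step).** Ionisation of the allylic perrhenate may outrun the sigmatropic shift and the acetal capture. That would lead to elimination, or to capture of the allyl cation at C13 by the C9 hydroxyl as a six-membered ether. Equilibration may also stop short, leaving C11 epimers, and the silyl ether may be lost if adventitious acid builds up.

Fallback, from 4 back to 10: the syn acetal is built by conjugate addition instead of transposition. Cross-metathesis of 4 with methyl acrylate (second-generation Hoveyda–Grubbs catalyst, CH2Cl2, 40 °C) gives methyl (2E,5S)-7-(tert-butyldiphenylsilyloxy)-5-hydroxyhept-2-enoate F1. Benzaldehyde with catalytic KOtBu in THF at 0 °C adds the hemiacetal alkoxide to the enoate under equilibrating conditions and gives the all-cis acetal methyl 2-[(2R,4R,6R)-6-[2-(tert-butyldiphenylsilyloxy)ethyl]-2-phenyl-1,3-dioxan-4-yl]acetate F2, with C11 syn to C9. iBu2AlH at −78 °C gives 2-[(2R,4R,6R)-6-[2-(tert-butyldiphenylsilyloxy)ethyl]-2-phenyl-1,3-dioxan-4-yl]acetaldehyde F3. A Wittig reaction with the ylide from heptyltriphenylphosphonium bromide and NaN(SiMe3)2 gives tert-butyl{2-[(2S,4R,6S)-6-[(Z)-non-2-enyl]-2-phenyl-1,3-dioxan-4-yl]ethoxy}diphenylsilane F4. Diimide reduction as in step 5 returns the route at 10.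

**Step 10.** Facial selectivity may erode, because the directing C9 oxygen is an acetal oxygen held in a ring; its dipole and conformational preferences differ from those of the benzyl-type ethers for which the 1,3-anti rule is most reliable. The Lewis acid may open the benzylidene acetal, and 12 may undergo β-elimination on handling.

Fallback, from 11 back to 22: C7 is set by catalyst control and C5 by conjugate addition. The allylation of step 2 is repeated on 11 with 3 ([Ir(cod)Cl]2, the bisphosphine antipode that gives the target configuration at C7) and gives (2S)-1-[(2S,4R,6S)-6-nonyl-2-phenyl-1,3-dioxan-4-yl]pent-4-en-2-ol F5. Cross-metathesis with methyl acrylate gives methyl (2E,5S)-5-hydroxy-6-[(2S,4R,6S)-6-nonyl-2-phenyl-1,3-dioxan-4-yl]hex-2-enoate F6. Benzaldehyde and catalytic KOtBu close a second syn benzylidene acetal and set C5 in methyl 2-[(2R,4R,6R)-6-{[(2S,4S,6S)-6-nonyl-2-phenyl-1,3-dioxan-4-yl]methyl}-2-phenyl-1,3-dioxan-4-yl]acetate F7. Claisen condensation with 20 as in step 13 gives methyl 4-[(2R,4R,6R)-6-{[(2S,4S,6S)-6-nonyl-2-phenyl-1,3-dioxan-4-yl]methyl}-2-phenyl-1,3-dioxan-4-yl]-3-oxobutanoate F8. Hydrogenolysis of both acetals (H2, Pd(OH)2/C, EtOAc) returns the route at 22, which is lactonised with K2CO3 in MeOH as in step 14.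

**Step 13.** Proton transfer from C4 of 19 to the enolate may compete with addition and be followed by expulsion of the C5 acetal oxygen. Self-condensation of the enolate of 20 may use up the nucleophile before conversion is complete.

Fallback, from 19 back to 21: the acyl group is activated instead of being attacked as an ester. LiOH in THF/H2O gives 2-[(4R,6R)-2,2-dimethyl-6-{[(2S,4S,6S)-6-nonyl-2-phenyl-1,3-dioxan-4-yl]methyl}-1,3-dioxan-4-yl]acetic acid F9. 1,1'-Carbonyldiimidazole in THF gives 1-{2-[(4R,6R)-2,2-dimethyl-6-{[(2S,4S,6S)-6-nonyl-2-phenyl-1,3-dioxan-4-yl]methyl}-1,3-dioxan-4-yl]acetyl}imidazole F10. Mg(O2CCH2CO2Me)2 acylates and decarboxylates under near-neutral conditions and returns the route at 21.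

**Step 14.** During the acid stage the C7 hydroxyl may add to the C3 ketone and the hemiketal may dehydrate. Under K2CO3, retro-aldol scission across C4–C5 or elimination of the C5 oxygen may compete with lactonisation. The polar vinylogous acid may also be lost on isolation.

Fallback, from 19 to 23: the ring is closed under acid from a tert-butyl ester instead of under base from a methyl ester. Claisen condensation of 19 with the lithium enolate of tert-butyl acetate (LiN(iPr)2, THF, −78 °C) gives tert-butyl 4-[(4R,6R)-2,2-dimethyl-6-{[(2S,4S,6S)-6-nonyl-2-phenyl-1,3-dioxan-4-yl]methyl}-1,3-dioxan-4-yl]-3-oxobutanoate F11. CF3CO2H in wet CH2Cl2 (0 °C to rt) removes both acetals and the tert-butyl group and closes the lactone, arriving directly at 23.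

**Step 2.** Enantioselectivity may be insufficient, or the sense of induction may be opposite for this particular silyl ether. Either would pass through the key step unnoticed, because C11 follows C9. The allyl donor may also be reduced instead of transferred.

Fallback, from 2 back to 4: the aldehyde oxidation level and a stoichiometric chiral reagent are used. Oxidation of 2 (TEMPO, PhI(OAc)2) gives 3-(tert-butyldiphenylsilyloxy)propanal F12. Allylboration with the antipode of B-allyldiisopinocampheylborane that gives the S alcohol (Et2O, −78 °C; NaOH, H2O2) returns the route at 4.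

## Further compounds

F1 | step 4 | methyl (2E,5S)-7-(tert-butyldiphenylsilyloxy)-5-hydroxyhept-2-enoate | COC(=O)/C=C/C[C@H](O)CCO[Si](C(C)(C)C)(c1ccccc1)c1ccccc1
F2 | step 4 | methyl 2-[(2R,4R,6R)-6-[2-(tert-butyldiphenylsilyloxy)ethyl]-2-phenyl-1,3-dioxan-4-yl]acetate | COC(=O)C[C@H]1C[C@@H](CCO[Si](C(C)(C)C)(c2ccccc2)c2ccccc2)O[C@@H](c2ccccc2)O1
F3 | step 4 | 2-[(2R,4R,6R)-6-[2-(tert-butyldiphenylsilyloxy)ethyl]-2-phenyl-1,3-dioxan-4-yl]acetaldehyde | O=CC[C@H]1C[C@@H](CCO[Si](C(C)(C)C)(c2ccccc2)c2ccccc2)O[C@@H](c2ccccc2)O1
F4 | step 4 | tert-butyl{2-[(2S,4R,6S)-6-[(Z)-non-2-enyl]-2-phenyl-1,3-dioxan-4-yl]ethoxy}diphenylsilane | CCCCCC/C=C\C[C@H]1C[C@@H](CCO[Si](C(C)(C)C)(c2ccccc2)c2ccccc2)O[C@@H](c2ccccc2)O1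
F5 | step 10 | (2S)-1-[(2S,4R,6S)-6-nonyl-2-phenyl-1,3-dioxan-4-yl]pent-4-en-2-ol | CCCCCCCCC[C@H]1C[C@@H](C[C@@H](O)CC=C)O[C@@H](c2ccccc2)O1
F6 | step 10 | methyl (2E,5S)-5-hydroxy-6-[(2S,4R,6S)-6-nonyl-2-phenyl-1,3-dioxan-4-yl]hex-2-enoate | CCCCCCCCC[C@H]1C[C@@H](C[C@@H](O)C/C=C/C(=O)OC)O[C@@H](c2ccccc2)O1
F7 | step 10 | methyl 2-[(2R,4R,6R)-6-{[(2S,4S,6S)-6-nonyl-2-phenyl-1,3-dioxan-4-yl]methyl}-2-phenyl-1,3-dioxan-4-yl]acetate | CCCCCCCCC[C@H]1C[C@@H](C[C@@H]2C[C@H](CC(=O)OC)O[C@H](c3ccccc3)O2)O[C@@H](c3ccccc3)O1
F8 | step 10 | methyl 4-[(2R,4R,6R)-6-{[(2S,4S,6S)-6-nonyl-2-phenyl-1,3-dioxan-4-yl]methyl}-2-phenyl-1,3-dioxan-4-yl]-3-oxobutanoate | CCCCCCCCC[C@H]1C[C@@H](C[C@@H]2C[C@H](CC(=O)CC(=O)OC)O[C@H](c3ccccc3)O2)O[C@@H](c3ccccc3)O1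
F9 | step 13 | 2-[(4R,6R)-2,2-dimethyl-6-{[(2S,4S,6S)-6-nonyl-2-phenyl-1,3-dioxan-4-yl]methyl}-1,3-dioxan-4-yl]acetic acid | CCCCCCCCC[C@H]1C[C@@H](C[C@@H]2C[C@H](CC(=O)O)OC(C)(C)O2)O[C@@H](c3ccccc3)O1
F10 | step 13 | 1-{2-[(4R,6R)-2,2-dimethyl-6-{[(2S,4S,6S)-6-nonyl-2-phenyl-1,3-dioxan-4-yl]methyl}-1,3-dioxan-4-yl]acetyl}imidazole | CCCCCCCCC[C@H]1C[C@@H](C[C@@H]2C[C@H](CC(=O)n3ccnc3)OC(C)(C)O2)O[C@@H](c3ccccc3)O1
F11 | step 14 | tert-butyl 4-[(4R,6R)-2,2-dimethyl-6-{[(2S,4S,6S)-6-nonyl-2-phenyl-1,3-dioxan-4-yl]methyl}-1,3-dioxan-4-yl]-3-oxobutanoate | CCCCCCCCC[C@H]1C[C@@H](C[C@@H]2C[C@H](CC(=O)CC(=O)OC(C)(C)C)OC(C)(C)O2)O[C@@H](c3ccccc3)O1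
F12 | step 2 | 3-(tert-butyldiphenylsilyloxy)propanal | O=CCCO[Si](C(C)(C)C)(c1ccccc1)c1ccccc1
A1 | alternative 1 | (S)-1-{2-[(S)-2-(tert-butyldimethylsilyloxy)undecyl]-1,3-dithian-2-yl}pent-4-en-2-ol | CCCCCCCCC[C@H](O[Si](C)(C)C(C)(C)C)CC1(SCCCS1)C[C@@H](O)CC=C
A2 | alternative 1 | 2-(tert-butyldimethylsilyl)-1,3-dithiane | CC(C)(C)[Si](C)(C)C1SCCCS1
A3 | alternative 1 | (S)-2-nonyloxirane | CCCCCCCCC[C@H]1CO1
A4 | alternative 1 | (S)-2-allyloxirane | C=CC[C@H]1CO1
A5 | alternative 2 | 2-[2,4,6-tris(tert-butyldimethylsilyloxy)pentadecyl]oxirane, the C4–C20 terminal epoxide with the target configurations at C5, C7, C9 and C11 | CCCCCCCCC[C@H](O[Si](C)(C)C(C)(C)C)C[C@H](O[Si](C)(C)C(C)(C)C)C[C@@H](O[Si](C)(C)C(C)(C)C)C[C@@H]1CO1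
A6 | alternative 2 | 4-[2,4,6-tris(tert-butyldimethylsilyloxy)pentadecyl]oxetan-2-one, the C3–C20 β-lactone with the target configurations at C5, C7, C9 and C11 | CCCCCCCCC[C@H](O[Si](C)(C)C(C)(C)C)C[C@H](O[Si](C)(C)C(C)(C)C)C[C@@H](O[Si](C)(C)C(C)(C)C)C[C@@H]1CC(=O)O1
A7 | alternative 2 | carbon monoxide | [C-]#[O+]
A8 | alternative 3 | chloroacetaldehyde | ClCC=O
A9 | alternative 3 | acetaldehyde | CC=O
A10 | alternative 3 | (4R,6S)-6-(chloromethyl)oxane-2,4-diol (anomeric mixture) | ClC[C@@H]1C[C@@H](O)CC(O)O1
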